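(The numbers are assumed.)

Count the partner before anything else in this flask.

    substrate + partner → intermediate (k1 = 0.0786 L mol⁻¹ s⁻¹)
    intermediate ⇌ target (K2 = 9.8, k2 = 0.00492 s⁻¹)
    2 partner → self-condensation product (k3 = 0.00659 L mol⁻¹ s⁻¹)

substrate 20 mM; partner 14.0 mM (fed, over 40 s); time 10 h

- two of one species on the left: rate k times its square, two consumed each time
- the reaction counts as stopped when no species that holds the substrate changes by six tenths of a point or more over the second half of the time
- run time (flask): 10 h

* why nothing more happens at 10 h, or that something still does (it is still moving / forward and back rates have come level / all of the substrate has reacted / the partner has run out first)
* how much of the substrate has reacted by 10 h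
* how much target there is at 10 h, in percent of the substrate charged
* how much intermediate there is at 10 h, in percent of the substrate charged

Set up a small table with a row for each thing that can happen to the partner, and read it downward.

The first row is the zero of the scale: one partner per substrate, none lost. With 14.0 mM against 20 mM, the partner is the limiting reagent, and this row allows 70.0 % conversion. Its feed of 40 s is shorter than the substrate's half-life of 0.17 h, reckoned with the whole partner charge present, so treat it as one charge.

The second row is the leak. At any moment, partner lost to self-condensation stands to partner reaching substrate as 2·k3·c(partner) to k1·c(substrate), which is 0.117 at the start. As c(partner) falls this ratio sinks towards zero, so I take 0.0587, half of its starting value, as the mean leak, the partner lost per partner that reaches substrate. Dividing the first row by one plus the leak gives 66.1 %.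

The last row is the split. The forward half-life of the intermediate, 2.3 min, is short against 10 h, and so is the substrate's. I therefore expect a stopped flask with target at 60.0 % and intermediate at 6.12 %.

The forecast says the partner has run out first, with 65.2 % reacted, and it puts target at 59.2 % and intermediate at 6 % on the ground that “the converted material simply splits about 10.8 parts into 9.8 target and 1 intermediate”. My conversion stands 0.90 percentage points above its figure.

The flask gives 65.1 % reacted, 59.0 % target and 6.03 % intermediate, and the partner has run out first, with 0 % of its charge left at 10.0 h. These values lie within the forecast's ranges; a partner charge of 12.7 mM or 15.3 mM moves target by 5 points and out of them. The 0.493 mM of self-condensation product in the flask holds twice its amount of partner, so the mean leak read there is 0.0758, above my 0.0587.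

Now take the neighbour with 8.4 mM of partner. Its mean leak reckons to 0.0352, which gives 40.6 % conversion and 36.8 % target. That neighbour gives 40.4 % and 36.6 %.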